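TBS = tert-butyldimethylsilyl throughout.

**Retrosynthetic overview**
1. Target 21 ⇐ tetrasilyl flavanone 20 (global desilylation) ⇐ aldehyde 19 by cutting the C3–C4 bond of ring C; forward, an enantioselective intramolecular alkene hydroacylation.
2. Enabling feature: in ring C the carbonyl carbon C4 sits on arene carbon C4a ortho to O1, C3 is an unsubstituted CH2, and C2 carries O1, the catechol ring and one H. The flavanone is therefore an isomer of the achiral 2-(1-arylvinyloxy)benzaldehyde 19, and adding the formyl C–H across the vinyl ether makes ring C, the ketone and the only stereocentre at once.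
3. 19 ⇐ aryl ester 16 (carbonyl methylenation builds the vinyl ether; the formyl group travels as a dioxolane) ⇐ phenol 12 + acid 15.
4. 12 ⇐ seven-membered lactone 9: ring-closing metathesis of a 4-O-methacrylate onto a C3-allyl group fixes the Z geometry in a temporary ring, which is then reduced open; the allyl group comes from O-allylation and Claisen rearrangement of 2,4-dihydroxybenzaldehyde 1.
5. Ring order: rings A and B are bought; temporary oxepinone ring (formed in step 5, opened in step 6); ring C last (step 12).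

Key step: step 12

Assumption: the sense of asymmetric induction of the rhodium catalyst cannot be predicted with certainty for this new substrate; the DTBM-SEGPHOS enantiomer that gives the 2S product is to be chosen by trial.

**Step 1**
Reactants: 1 2,4-dihydroxybenzaldehyde; 2 allyl bromide
Product: 3 2-hydroxy-4-(prop-2-en-1-yloxy)benzaldehyde
Conditions: K2CO3 (1.0 equiv), acetone, reflux
Reagents that add atoms: allyl bromide 2, C=CCBr
Why: Williamson O-allylation should occur at the 4-hydroxyl only, because the 2-hydroxyl is held in a hydrogen bond to the formyl group and is less nucleophilic.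

**Step 2**
Reactants: 3 2-hydroxy-4-(prop-2-en-1-yloxy)benzaldehyde
Product: 4 2,4-dihydroxy-3-(prop-2-en-1-yl)benzaldehyde
Conditions: N,N-diethylaniline, 190 °C, argon
Reagents that add atoms: none
Why: Aromatic Claisen rearrangement ([3,3] shift, then tautomerisation) should deliver the allyl group to C3 between the two oxygens, as is usual for 4-allyloxy-2-hydroxyaryl carbonyl compounds in which the chelate ring fixes the more reactive double bond at C3–C4.

**Step 3**
Reactants: 4 2,4-dihydroxy-3-(prop-2-en-1-yl)benzaldehyde; 5 methacryloyl chloride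
Product: 6 4-formyl-3-hydroxy-2-(prop-2-en-1-yl)phenyl 2-methylprop-2-enoate
Conditions: Et3N (1.1 equiv), CH2Cl2, −20 to 0 °C
Reagents that add atoms: methacryloyl chloride 5, CC(=C)C(Cl)=O
Why: Selective O-acylation, since one equivalent of acid chloride should esterify the free 4-hydroxyl while the chelated 2-hydroxyl reacts much more slowly.

**Step 4**
Reactants: 6 4-formyl-3-hydroxy-2-(prop-2-en-1-yl)phenyl 2-methylprop-2-enoate; 7 1,2-bis(trimethylsilyloxy)ethane
Product: 8 4-(1,3-dioxolan-2-yl)-3-hydroxy-2-(prop-2-en-1-yl)phenyl 2-methylprop-2-enoate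
Conditions: Me3SiOTf (10 mol%), CH2Cl2, −78 to −20 °C; then pyridine, aq. NaHCO3
Reagents that add atoms: 1,2-bis(trimethylsilyloxy)ethane 7, C[Si](C)(C)OCCO[Si](C)(C)C
Why: Silyl-triflate-catalysed acetalisation with a bis-silylated diol (aprotic, low temperature) should mask the formyl group as a dioxolane, so that it survives the hydride of step 6 and the titanium reagent of step 10, without harming the ester or the ortho-allylphenol.

**Step 5**
Reactants: 8 4-(1,3-dioxolan-2-yl)-3-hydroxy-2-(prop-2-en-1-yl)phenyl 2-methylprop-2-enoate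
Product: 9 7-(1,3-dioxolan-2-yl)-6-hydroxy-3-methyl-1-benzoxepin-2(5H)-one
Conditions: second-generation Grubbs catalyst (H2IMes)(PCy3)Cl2Ru=CHPh (5 mol%), 1,4-benzoquinone (10 mol%), toluene (0.005 M), 80 °C
Reagents that add atoms: none
Why: Ring-closing metathesis of the allyl group with the methacrylate should give the seven-membered unsaturated lactone, in which the new trisubstituted alkene can only be cis in the ring, so the carbonyl carbon (the later CH2OH) and the benzylic CH2 are placed on the same side (Z).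

**Step 6**
Reactants: 9 7-(1,3-dioxolan-2-yl)-6-hydroxy-3-methyl-1-benzoxepin-2(5H)-one
Product: 10 4-(1,3-dioxolan-2-yl)-2-[(2Z)-4-hydroxy-3-methylbut-2-en-1-yl]benzene-1,3-diol
Conditions: i-Bu2AlH (5 equiv), THF, −78 to −40 °C; aq. potassium sodium tartrate (KNaC4H4O6), work-up kept at pH 7 or above
Reagents that add atoms: none
Why: 1,2-Reduction of the enoate lactone with excess i-Bu2AlH should open the ring to the phenol and the allylic alcohol with the alkene geometry untouched, the dioxolane being inert at low temperature.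

**Step 7**
Reactants: 10 4-(1,3-dioxolan-2-yl)-2-[(2Z)-4-hydroxy-3-methylbut-2-en-1-yl]benzene-1,3-diol; 11 tert-butyldimethylsilyl chloride
Product: 12 3-[(TBS)oxy]-2-[(2Z)-4-[(TBS)oxy]-3-methylbut-2-en-1-yl]-6-(1,3-dioxolan-2-yl)phenol
Conditions: TBSCl (2.1 equiv), imidazole, DMF, 0 °C
Reagents that add atoms: tert-butyldimethylsilyl chloride 11, CC(C)(C)[Si](C)(C)Cl
Why: Silylation with silyl chloride and imidazole should take the primary alcohol and the less hindered phenol, while the phenol flanked by the dioxolane and the side chain (hydrogen-bonded to an acetal oxygen) stays free for step 9.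

**Step 8**
Reactants: 13 3,4-dihydroxybenzoic acid; 11 tert-butyldimethylsilyl chloride
Product: 15 3,4-bis[(TBS)oxy]benzoic acid, via tris-silylated silyl ester 14 (not isolated)
Conditions: TBSCl (3.3 equiv), imidazole, DMF, rt; then AcOH, THF, H2O, rt
Reagents that add atoms: tert-butyldimethylsilyl chloride 11, CC(C)(C)[Si](C)(C)Cl
Why: Exhaustive silylation followed by selective hydrolysis of the labile silyl ester (aryl silyl ethers survive dilute acetic acid) is the standard entry to the bis-silylated acid.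

**Step 9**
Reactants: 12 3-[(TBS)oxy]-2-[(2Z)-4-[(TBS)oxy]-3-methylbut-2-en-1-yl]-6-(1,3-dioxolan-2-yl)phenol; 15 3,4-bis[(TBS)oxy]benzoic acid
Product: 16 3-[(TBS)oxy]-2-[(2Z)-4-[(TBS)oxy]-3-methylbut-2-en-1-yl]-6-(1,3-dioxolan-2-yl)phenyl 3,4-bis[(TBS)oxy]benzoate
Conditions: DCC (1.3 equiv), DMAP (1 equiv), CH2Cl2, rt
Reagents that add atoms: 3,4-bis[(TBS)oxy]benzoic acid 15, OC(=O)c1ccc(O[Si](C)(C)C(C)(C)C)c(O[Si](C)(C)C(C)(C)C)c1
Why: Steglich esterification (carbodiimide activation with acyl transfer by DMAP) should acylate the only free hydroxyl, the hindered phenol.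

**Step 10**
Reactants: 16 3-[(TBS)oxy]-2-[(2Z)-4-[(TBS)oxy]-3-methylbut-2-en-1-yl]-6-(1,3-dioxolan-2-yl)phenyl 3,4-bis[(TBS)oxy]benzoate; 17 dimethyltitanocene
Product: 18 2-{2-[(1-{3,4-bis[(TBS)oxy]phenyl}ethenyl)oxy]-4-[(TBS)oxy]-3-[(2Z)-4-[(TBS)oxy]-3-methylbut-2-en-1-yl]phenyl}-1,3-dioxolane
Conditions: Cp2TiMe2 (3 equiv), toluene, 75 °C, dark
Reagents that add atoms: dimethyltitanocene 17 (supplies CH2), C[Ti](C)(C1C=CC=C1)C1C=CC=C1 (cyclopentadienyl rings drawn σ-bonded)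
Why: Petasis carbonyl methylenation (loss of methane to Cp2Ti=CH2, [2+2] addition to the ester carbonyl and cycloreversion) converts aryl benzoates into 1-aryloxy-1-arylethenes and tolerates silyl ethers, acetals and alkenes.

**Step 11**
Reactants: 18 2-{2-[(1-{3,4-bis[(TBS)oxy]phenyl}ethenyl)oxy]-4-[(TBS)oxy]-3-[(2Z)-4-[(TBS)oxy]-3-methylbut-2-en-1-yl]phenyl}-1,3-dioxolane
Product: 19 2-[(1-{3,4-bis[(TBS)oxy]phenyl}ethenyl)oxy]-4-[(TBS)oxy]-3-[(2Z)-4-[(TBS)oxy]-3-methylbut-2-en-1-yl]benzaldehyde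
Conditions: PPTS (10 mol%), aqueous acetone, 0 °C to rt, monitored; Et3N quench
Reagents that add atoms: water, O
Why: Acid-catalysed acetal hydrolysis, in which ionisation of the acetal to an oxocarbenium ion stabilised by the para silyloxy group should be much faster than carbon protonation of the electron-poor aryl vinyl ether, so a short buffered treatment should free the aldehyde selectively.

**Step 12**
Reactants: 19 2-[(1-{3,4-bis[(TBS)oxy]phenyl}ethenyl)oxy]-4-[(TBS)oxy]-3-[(2Z)-4-[(TBS)oxy]-3-methylbut-2-en-1-yl]benzaldehyde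
Product: 20 (2S)-2-{3,4-bis[(TBS)oxy]phenyl}-7-[(TBS)oxy]-8-[(2Z)-4-[(TBS)oxy]-3-methylbut-2-en-1-yl]-2,3-dihydro-4H-chromen-4-one
Conditions: [Rh(cod)Cl]2 (2.5 mol%), DTBM-SEGPHOS (5.5 mol%, enantiomer matched to the required 2S configuration), NaB[3,5-(CF3)2C6H3]4 (5 mol%), 1,2-dichloroethane, 60 °C
Reagents that add atoms: none
Why: Proposed new method: cationic monovalent rhodium should insert into the formyl C–H bond of 19 to give an acyl hydride of trivalent rhodium chelated by the vinyl ether oxygen, the hydride then adds to the alkene carbon that bears oxygen and aryl (the later C2), and the seven-membered acyl–alkyl rhodacycle closes the C3–C4 bond by reductive elimination, so an achiral aldehyde is isomerised to the flavanone in one operation. The closest known reaction type is the rhodium–bisphosphine-catalysed enantioselective endo-hydroacylation of 1,1-disubstituted alkenes held ortho to a benzaldehyde (ortho-allylbenzaldehydes to 3-substituted tetralones) and of 4-substituted pent-4-enals to 3-substituted cyclopentanones; an α-aryl vinyl ether has not been shown in this role. Ring C is closed in the 6-endo mode. The C2 stereocentre is set in the hydride insertion by the chiral bisphosphine, which must select the Re face of the aryl-bearing alkene carbon to give 2S. The step needs endo over exo regioselectivity, which the 1,1-disubstitution secures because the exo path would demand a tertiary rhodium alkyl and reductive elimination to a quaternary centre, and it needs hydroacylation to outrun decarbonylation, which chelation by the ether oxygen favours. The side-chain alkene is meta to the formyl group and cannot reach it, and the oxygen β to rhodium lies inside the metallacycle, where elimination is geometrically hindered.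

**Step 13**
Reactants: 20 (2S)-2-{3,4-bis[(TBS)oxy]phenyl}-7-[(TBS)oxy]-8-[(2Z)-4-[(TBS)oxy]-3-methylbut-2-en-1-yl]-2,3-dihydro-4H-chromen-4-one
Product: 21 (2S)-2-(3,4-dihydroxyphenyl)-7-hydroxy-8-[(2Z)-4-hydroxy-3-methylbut-2-en-1-yl]-2,3-dihydro-4H-chromen-4-one
Conditions: HF·pyridine, pyridine, THF, 0 °C to rt
Reagents that add atoms: none
Why: Fluoride-mediated cleavage of the four silyl ethers under buffered, weakly acidic conditions should free the phenols and the allylic alcohol without ring opening of the flavanone, so the C2 stereocentre is not scrambled.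

**Compound list**
1 | 2,4-dihydroxybenzaldehyde | O=Cc1ccc(O)cc1O | starting material
2 | allyl bromide | C=CCBr | starting material
3 | 2-hydroxy-4-(prop-2-en-1-yloxy)benzaldehyde | O=Cc1ccc(OCC=C)cc1O | intermediate
4 | 2,4-dihydroxy-3-(prop-2-en-1-yl)benzaldehyde | O=Cc1ccc(O)c(CC=C)c1O | intermediate
5 | methacryloyl chloride | CC(=C)C(Cl)=O | starting material
6 | 4-formyl-3-hydroxy-2-(prop-2-en-1-yl)phenyl 2-methylprop-2-enoate | CC(=C)C(=O)Oc1ccc(C=O)c(O)c1CC=C | intermediate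
7 | 1,2-bis(trimethylsilyloxy)ethane | C[Si](C)(C)OCCO[Si](C)(C)C | starting material
8 | 4-(1,3-dioxolan-2-yl)-3-hydroxy-2-(prop-2-en-1-yl)phenyl 2-methylprop-2-enoate | CC(=C)C(=O)Oc1ccc(C2OCCO2)c(O)c1CC=C | intermediate
9 | 7-(1,3-dioxolan-2-yl)-6-hydroxy-3-methyl-1-benzoxepin-2(5H)-one | CC1=CCc2c(O)c(C3OCCO3)ccc2OC1=O | intermediate
10 | 4-(1,3-dioxolan-2-yl)-2-[(2Z)-4-hydroxy-3-methylbut-2-en-1-yl]benzene-1,3-diol | C/C(=C/Cc1c(O)ccc(C2OCCO2)c1O)CO | intermediate
11 | tert-butyldimethylsilyl chloride | CC(C)(C)[Si](C)(C)Cl | starting material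
12 | 3-[(TBS)oxy]-2-[(2Z)-4-[(TBS)oxy]-3-methylbut-2-en-1-yl]-6-(1,3-dioxolan-2-yl)phenol | C/C(=C/Cc1c(O[Si](C)(C)C(C)(C)C)ccc(C2OCCO2)c1O)CO[Si](C)(C)C(C)(C)C | intermediate
13 | 3,4-dihydroxybenzoic acid | OC(=O)c1ccc(O)c(O)c1 | starting material
14 | tert-butyldimethylsilyl 3,4-bis[(TBS)oxy]benzoate | CC(C)(C)[Si](C)(C)OC(=O)c1ccc(O[Si](C)(C)C(C)(C)C)c(O[Si](C)(C)C(C)(C)C)c1 | intermediate (not isolated)
15 | 3,4-bis[(TBS)oxy]benzoic acid | OC(=O)c1ccc(O[Si](C)(C)C(C)(C)C)c(O[Si](C)(C)C(C)(C)C)c1 | intermediate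
16 | 3-[(TBS)oxy]-2-[(2Z)-4-[(TBS)oxy]-3-methylbut-2-en-1-yl]-6-(1,3-dioxolan-2-yl)phenyl 3,4-bis[(TBS)oxy]benzoate | C/C(=C/Cc1c(O[Si](C)(C)C(C)(C)C)ccc(C2OCCO2)c1OC(=O)c1ccc(O[Si](C)(C)C(C)(C)C)c(O[Si](C)(C)C(C)(C)C)c1)CO[Si](C)(C)C(C)(C)C | intermediate
17 | dimethyltitanocene, Cp2TiMe2 | C[Ti](C)(C1C=CC=C1)C1C=CC=C1 | starting material
18 | 2-{2-[(1-{3,4-bis[(TBS)oxy]phenyl}ethenyl)oxy]-4-[(TBS)oxy]-3-[(2Z)-4-[(TBS)oxy]-3-methylbut-2-en-1-yl]phenyl}-1,3-dioxolane | C/C(=C/Cc1c(O[Si](C)(C)C(C)(C)C)ccc(C2OCCO2)c1OC(=C)c1ccc(O[Si](C)(C)C(C)(C)C)c(O[Si](C)(C)C(C)(C)C)c1)CO[Si](C)(C)C(C)(C)C | intermediate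
19 | 2-[(1-{3,4-bis[(TBS)oxy]phenyl}ethenyl)oxy]-4-[(TBS)oxy]-3-[(2Z)-4-[(TBS)oxy]-3-methylbut-2-en-1-yl]benzaldehyde | C/C(=C/Cc1c(O[Si](C)(C)C(C)(C)C)ccc(C=O)c1OC(=C)c1ccc(O[Si](C)(C)C(C)(C)C)c(O[Si](C)(C)C(C)(C)C)c1)CO[Si](C)(C)C(C)(C)C | intermediate
20 | (2S)-2-{3,4-bis[(TBS)oxy]phenyl}-7-[(TBS)oxy]-8-[(2Z)-4-[(TBS)oxy]-3-methylbut-2-en-1-yl]-2,3-dihydro-4H-chromen-4-one | C/C(=C/Cc1c(O[Si](C)(C)C(C)(C)C)ccc2c1O[C@H](c1ccc(O[Si](C)(C)C(C)(C)C)c(O[Si](C)(C)C(C)(C)C)c1)CC2=O)CO[Si](C)(C)C(C)(C)C | intermediate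
21 | (2S)-2-(3,4-dihydroxyphenyl)-7-hydroxy-8-[(2Z)-4-hydroxy-3-methylbut-2-en-1-yl]-2,3-dihydro-4H-chromen-4-one | C/C(=C/Cc1c(O)ccc2c1O[C@H](c1ccc(O)c(O)c1)CC2=O)CO | target

**Step count and risks**
Total step count: 13. Longest linear sequence: 12 (steps 1–7 and 9–13; step 8 prepares acid 15 on the side).

Steps most likely to fail:

1. Step 12 (Proposed new method). The acyl rhodium hydride may lose CO (decarbonylation) faster than it inserts the hindered, electron-rich vinyl ether, insertion may take the exo sense, or facial discrimination may be poor. Fallback by known chemistry (asymmetric conjugate addition of an arylboronic acid to a chromone), setting out from compound 12 and coming back at compound 20: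
 - The dioxolane of 12 is hydrolysed (PPTS, aqueous acetone) to the salicylaldehyde 4-[(TBS)oxy]-3-[(2Z)-4-[(TBS)oxy]-3-methylbut-2-en-1-yl]-2-hydroxybenzaldehyde F1.
 - HC≡CMgBr (excess, THF, 0 °C) should give the propargylic alcohol 1-{4-[(TBS)oxy]-3-[(2Z)-4-[(TBS)oxy]-3-methylbut-2-en-1-yl]-2-hydroxyphenyl}prop-2-yn-1-ol F2.
 - MnO2 (CH2Cl2) should give the ynone 1-{4-[(TBS)oxy]-3-[(2Z)-4-[(TBS)oxy]-3-methylbut-2-en-1-yl]-2-hydroxyphenyl}prop-2-yn-1-one F3.
 - Amine-catalysed 6-endo oxa-Michael cyclisation (Et2NH cat., THF) should give the chromone 7-[(TBS)oxy]-8-[(2Z)-4-[(TBS)oxy]-3-methylbut-2-en-1-yl]-4H-chromen-4-one F4.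
 - The aryl donor is made from commercial 4-bromobenzene-1,2-diol by silylation (TBSCl, imidazole) to 4-bromo-1,2-bis[(TBS)oxy]benzene F5, then bromine–lithium exchange and borylation (n-BuLi, THF, −78 °C; B(Oi-Pr)3; aqueous work-up) to {3,4-bis[(TBS)oxy]phenyl}boronic acid F6.
 - Palladium-catalysed enantioselective conjugate addition of F6 to F4 (Pd(OCOCF3)2, tert-butyl pyridine–oxazoline ligand of the configuration that gives 2S, NH4PF6, water, 1,2-dichloroethane, 60 °C) should then give 20.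

2. Step 11. During acetal cleavage the vinyl ether may be hydrolysed, or the oxocarbenium ion may be captured by the neighbouring vinyl ether in a cationic cyclisation. The fallback removes the acetal before the vinyl ether exists and carries the carbon at the alcohol level, so no cation is formed next to the vinyl ether; it sets out from compound 16 and comes back at compound 19:
 - 16 is hydrolysed (PPTS, aqueous acetone) to the aldehyde 3-[(TBS)oxy]-2-[(2Z)-4-[(TBS)oxy]-3-methylbut-2-en-1-yl]-6-formylphenyl 3,4-bis[(TBS)oxy]benzoate F7.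
 - Reduction (NaBH4, CeCl3·7H2O, MeOH/THF, −40 °C, acetic acid quench) should give the alcohol 3-[(TBS)oxy]-2-[(2Z)-4-[(TBS)oxy]-3-methylbut-2-en-1-yl]-6-(hydroxymethyl)phenyl 3,4-bis[(TBS)oxy]benzoate F8.
 - Silylation (Et3SiCl, imidazole, CH2Cl2) should give the triethylsilyl ether 3-[(TBS)oxy]-2-[(2Z)-4-[(TBS)oxy]-3-methylbut-2-en-1-yl]-6-{[(triethylsilyl)oxy]methyl}phenyl 3,4-bis[(TBS)oxy]benzoate F9.
 - Petasis methylenation (Cp2TiMe2, toluene, 75 °C) should give the vinyl ether {[2-[(1-{3,4-bis[(TBS)oxy]phenyl}ethenyl)oxy]-4-[(TBS)oxy]-3-[(2Z)-4-[(TBS)oxy]-3-methylbut-2-en-1-yl]phenyl]methoxy}triethylsilane F10.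
 - Selective removal of the triethylsilyl group (HF·pyridine buffered with pyridine, THF, 0 °C) should give the alcohol {2-[(1-{3,4-bis[(TBS)oxy]phenyl}ethenyl)oxy]-4-[(TBS)oxy]-3-[(2Z)-4-[(TBS)oxy]-3-methylbut-2-en-1-yl]phenyl}methanol F11.
 - MnO2 (CH2Cl2) should then give 19.

3. Step 5. Ruthenium hydride species may isomerise the allyl group to a propenyl group before cyclisation (leading to a six-membered ring with loss of propene), or cross-metathesis may give oligomers instead of the seven-membered ring. The fallback builds the Z alkene by olefination instead of metathesis; it sets out from compound 4 and comes back at compound 10: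
 - 4 is acetalised (1,2-bis(trimethylsilyloxy)ethane, Me3SiOTf cat., CH2Cl2, −78 °C) to 4-(1,3-dioxolan-2-yl)-2-(prop-2-en-1-yl)benzene-1,3-diol F12.
 - Acetylation (Ac2O, pyridine, DMAP) gives 4-(1,3-dioxolan-2-yl)-2-(prop-2-en-1-yl)-1,3-phenylene diacetate F13.
 - Lemieux–Johnson cleavage (OsO4 cat., NaIO4, 2,6-lutidine, aqueous dioxane) should give the arylacetaldehyde 4-(1,3-dioxolan-2-yl)-2-(2-oxoethyl)-1,3-phenylene diacetate F14.
 - Still–Gennari olefination (ethyl 2-[bis(2,2,2-trifluoroethoxy)phosphoryl]propanoate, KN(SiMe3)2, 18-crown-6, THF, −78 °C) should give ethyl (2Z)-4-[2,6-bis(acetyloxy)-3-(1,3-dioxolan-2-yl)phenyl]-2-methylbut-2-enoate F15.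
 - Excess i-Bu2AlH (THF, −78 °C) should reduce the ester and cleave both acetates to give 10.

Further compounds
F1 | step 12 | 4-[(TBS)oxy]-3-[(2Z)-4-[(TBS)oxy]-3-methylbut-2-en-1-yl]-2-hydroxybenzaldehyde | C/C(=C/Cc1c(O[Si](C)(C)C(C)(C)C)ccc(C=O)c1O)CO[Si](C)(C)C(C)(C)C
F2 | step 12 | 1-{4-[(TBS)oxy]-3-[(2Z)-4-[(TBS)oxy]-3-methylbut-2-en-1-yl]-2-hydroxyphenyl}prop-2-yn-1-ol | C/C(=C/Cc1c(O[Si](C)(C)C(C)(C)C)ccc(C(O)C#C)c1O)CO[Si](C)(C)C(C)(C)C
F3 | step 12 | 1-{4-[(TBS)oxy]-3-[(2Z)-4-[(TBS)oxy]-3-methylbut-2-en-1-yl]-2-hydroxyphenyl}prop-2-yn-1-one | C/C(=C/Cc1c(O[Si](C)(C)C(C)(C)C)ccc(C(=O)C#C)c1O)CO[Si](C)(C)C(C)(C)C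
F4 | step 12 | 7-[(TBS)oxy]-8-[(2Z)-4-[(TBS)oxy]-3-methylbut-2-en-1-yl]-4H-chromen-4-one | C/C(=C/Cc1c(O[Si](C)(C)C(C)(C)C)ccc2c1OC=CC2=O)CO[Si](C)(C)C(C)(C)C
F5 | step 12 | 4-bromo-1,2-bis[(TBS)oxy]benzene | Brc1ccc(O[Si](C)(C)C(C)(C)C)c(O[Si](C)(C)C(C)(C)C)c1
F6 | step 12 | {3,4-bis[(TBS)oxy]phenyl}boronic acid | OB(O)c1ccc(O[Si](C)(C)C(C)(C)C)c(O[Si](C)(C)C(C)(C)C)c1
F7 | step 11 | 3-[(TBS)oxy]-2-[(2Z)-4-[(TBS)oxy]-3-methylbut-2-en-1-yl]-6-formylphenyl 3,4-bis[(TBS)oxy]benzoate | C/C(=C/Cc1c(O[Si](C)(C)C(C)(C)C)ccc(C=O)c1OC(=O)c1ccc(O[Si](C)(C)C(C)(C)C)c(O[Si](C)(C)C(C)(C)C)c1)CO[Si](C)(C)C(C)(C)C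
F8 | step 11 | 3-[(TBS)oxy]-2-[(2Z)-4-[(TBS)oxy]-3-methylbut-2-en-1-yl]-6-(hydroxymethyl)phenyl 3,4-bis[(TBS)oxy]benzoate | C/C(=C/Cc1c(O[Si](C)(C)C(C)(C)C)ccc(CO)c1OC(=O)c1ccc(O[Si](C)(C)C(C)(C)C)c(O[Si](C)(C)C(C)(C)C)c1)CO[Si](C)(C)C(C)(C)C
F9 | step 11 | 3-[(TBS)oxy]-2-[(2Z)-4-[(TBS)oxy]-3-methylbut-2-en-1-yl]-6-{[(triethylsilyl)oxy]methyl}phenyl 3,4-bis[(TBS)oxy]benzoate | C/C(=C/Cc1c(O[Si](C)(C)C(C)(C)C)ccc(CO[Si](CC)(CC)CC)c1OC(=O)c1ccc(O[Si](C)(C)C(C)(C)C)c(O[Si](C)(C)C(C)(C)C)c1)CO[Si](C)(C)C(C)(C)C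
F10 | step 11 | {[2-[(1-{3,4-bis[(TBS)oxy]phenyl}ethenyl)oxy]-4-[(TBS)oxy]-3-[(2Z)-4-[(TBS)oxy]-3-methylbut-2-en-1-yl]phenyl]methoxy}triethylsilane | C/C(=C/Cc1c(O[Si](C)(C)C(C)(C)C)ccc(CO[Si](CC)(CC)CC)c1OC(=C)c1ccc(O[Si](C)(C)C(C)(C)C)c(O[Si](C)(C)C(C)(C)C)c1)CO[Si](C)(C)C(C)(C)C
F11 | step 11 | {2-[(1-{3,4-bis[(TBS)oxy]phenyl}ethenyl)oxy]-4-[(TBS)oxy]-3-[(2Z)-4-[(TBS)oxy]-3-methylbut-2-en-1-yl]phenyl}methanol | C/C(=C/Cc1c(O[Si](C)(C)C(C)(C)C)ccc(CO)c1OC(=C)c1ccc(O[Si](C)(C)C(C)(C)C)c(O[Si](C)(C)C(C)(C)C)c1)CO[Si](C)(C)C(C)(C)C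
F12 | step 5 | 4-(1,3-dioxolan-2-yl)-2-(prop-2-en-1-yl)benzene-1,3-diol | C=CCc1c(O)ccc(C2OCCO2)c1O
F13 | step 5 | 4-(1,3-dioxolan-2-yl)-2-(prop-2-en-1-yl)-1,3-phenylene diacetate | CC(=O)Oc1ccc(C2OCCO2)c(OC(C)=O)c1CC=C
F14 | step 5 | 4-(1,3-dioxolan-2-yl)-2-(2-oxoethyl)-1,3-phenylene diacetate | CC(=O)Oc1ccc(C2OCCO2)c(OC(C)=O)c1CC=O
F15 | step 5 | ethyl (2Z)-4-[2,6-bis(acetyloxy)-3-(1,3-dioxolan-2-yl)phenyl]-2-methylbut-2-enoate | C/C(=C/Cc1c(OC(C)=O)ccc(C2OCCO2)c1OC(C)=O)C(=O)OCC
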